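**Plan**

- Retrosynthesis: remove the five benzyl ethers; put a tert-butoxycarbonyl helper back on C3; cut the C3–C4 bond of ring C (retro-benzoin: aryl aldehyde plus α-keto ester); cut the O1–C2 aryl ether; cut the two ring A–CH2 bonds.
- Forward: ring A is finished first (double C-benzylation of 2,4,6-trihydroxybenzaldehyde, then selective O-benzylation). The C2–C3 unit is hung on O1 as a β-chloro α-keto ester. Ring C is then closed by a carbene-catalysed benzoin addition, and the helper ester and the benzyl groups are taken off.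
- Enabling feature: ring C is an acyloin (C4=O, C3–OH) next to C2, a benzylic CH that carries the ring oxygen O1. With C3 held at the α-keto ester level, this C2–H enolises freely, so the open-chain precursor is a racemising mixture that a chiral carbene can drain through one enantiomer.
- Stereochemistry: C2 comes from this dynamic kinetic resolution. C3 is reset after decarboxylation under thermodynamic control by C2 (2,3-trans, both groups equatorial).

Key step: step 5

Assumption: the precatalyst of step 5 is 2-(pentafluorophenyl)-5a,10b-dihydro-4H,6H-indeno[2,1-b][1,2,4]triazolo[4,3-d][1,4]oxazin-2-ium tetrafluoroborate (C18H11BF9N3O, from cis-1-amino-2-indanol); both antipodes are accessible, and the one that drains the (R)-configured keto form of 9 is to be identified in a pilot run.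

Assumption: compounds 1, 2, 5 and 6 and benzyl bromide are purchased.

**Route**

Step 1
Reactants: 1 2,4,6-trihydroxybenzaldehyde; 2 4-(benzyloxy)benzyl alcohol (2.2 equiv)
Product: 3 3,5-bis[4-(benzyloxy)benzyl]-2,4,6-trihydroxybenzaldehyde
Conditions: Sc(OTf)3 (10 mol %), MeCN, 50 °C, slow addition of 2
Reagents that add atoms: none
Why: Friedel–Crafts benzylation, in which the Lewis acid ionises the 4-alkoxybenzyl alcohol to a stabilised cation that attacks the only two free positions of ring A (each flanked by two hydroxyls), so exhaustive substitution leaves no regiochemical question.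

Step 2
Reactants: 3 3,5-bis[4-(benzyloxy)benzyl]-2,4,6-trihydroxybenzaldehyde
Product: 4 4,6-bis(benzyloxy)-3,5-bis[4-(benzyloxy)benzyl]-2-hydroxybenzaldehyde
Conditions: BnBr (2.1 equiv), K2CO3, DMF, rt
Reagents that add atoms: benzyl bromide, BrCc1ccccc1
Why: Williamson etherification, in which the most acidic 4-OH and one of the two symmetry-equivalent ortho hydroxyls react while the last hydroxyl stays hydrogen-bonded to the formyl oxygen and should remain free for step 4.

Step 3
Reactants: 5 4-(benzyloxy)benzaldehyde; 6 tert-butyl dichloroacetate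
Product: 8 tert-butyl 3-[4-(benzyloxy)phenyl]-3-chloro-2-oxopropanoate (racemic), via α-chloroglycidic ester 7 (not isolated)
Conditions: t-BuOK (1.0 equiv), THF, −40 → 0 °C
Reagents that add atoms: none
Why: Darzens condensation of the dichloroacetate enolate gives the 2-chlorooxirane, which opens at the benzylic carbon (assisted by the 4-benzyloxy group) with 1,2-chloride shift to the β-chloro α-keto ester; the new stereocenter is racemic and need not be controlled.

Step 4
Reactants: 4 4,6-bis(benzyloxy)-3,5-bis[4-(benzyloxy)benzyl]-2-hydroxybenzaldehyde; 8 tert-butyl 3-[4-(benzyloxy)phenyl]-3-chloro-2-oxopropanoate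
Product: 9 tert-butyl 3-{3,5-bis(benzyloxy)-2,4-bis[4-(benzyloxy)benzyl]-6-formylphenoxy}-3-[4-(benzyloxy)phenyl]-2-oxopropanoate (racemic)
Conditions: K2CO3, acetone, 0 °C → rt
Reagents that add atoms: none
Why: Williamson-type SN2 displacement of a benzylic α-keto chloride by the phenoxide (any residual chloroepoxide 7 should give the same ether); the stereocenter is formed racemic on purpose, because it is stereolabile and is resolved dynamically in step 5.

Step 5
Reactants: 9 tert-butyl 3-{3,5-bis(benzyloxy)-2,4-bis[4-(benzyloxy)benzyl]-6-formylphenoxy}-3-[4-(benzyloxy)phenyl]-2-oxopropanoate (racemic)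
Product: 10 tert-butyl (2R,3R)-5,7-bis(benzyloxy)-6,8-bis[4-(benzyloxy)benzyl]-2-[4-(benzyloxy)phenyl]-3-hydroxy-4-oxochromane-3-carboxylate
Conditions: chiral triazolium tetrafluoroborate precatalyst (15 mol %), Et3N (30 mol %), toluene, rt → 40 °C, Ar
Reagents that add atoms: none
Why: Proposed new method: the triazolylidene adds to the aryl aldehyde of 9, the only carbonyl that can form a Breslow intermediate because the acceptor carbon sits at the ketone level of an α-keto ester, and the resulting acyl anion equivalent adds to the keto carbonyl in a 6-exo-trig closure that forms the C3–C4 bond and ring C before proton transfer releases the carbene. The closest known reaction types are the enantioselective intramolecular aldehyde–ketone benzoin cyclisation to 3-hydroxychroman-4-ones and dynamic kinetic benzoin additions to ketones with a stereolabile neighbouring carbon (β-stereogenic α-keto esters, 2-substituted 1,3-dicarbonyl compounds); a β-aryl-β-aryloxy α-keto ester tethered through the ether oxygen has not been used in this way. C2 is set by the catalyst: its hydrogen is benzylic, α to the ketone and on the carbon bearing O1, so the enantiomers of 9 should interconvert through the achiral enol under Et3N faster than either cyclises, and the chiral carbene drains the pool through the (R)-configured keto form. C3 is set under substrate control (aryl equatorial, hydroxyl equatorial and hydrogen-bonded to C4=O, ester axial) and its configuration is not relied on, because it is erased in step 6. The step needs chemoselectivity for benzoin closure over the 5-membered aldol closure of the C2 enol onto the aldehyde, which the highly stabilised enol should keep reversible and uphill, and over the redox elimination of the aryloxide that an aldehyde at C3 would allow, which the keto ester oxidation level excludes.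

Step 6
Reactants: 10 tert-butyl (2R,3R)-5,7-bis(benzyloxy)-6,8-bis[4-(benzyloxy)benzyl]-2-[4-(benzyloxy)phenyl]-3-hydroxy-4-oxochromane-3-carboxylate
Product: 13 (2R,3R)-5,7-bis(benzyloxy)-6,8-bis[4-(benzyloxy)benzyl]-2-[4-(benzyloxy)phenyl]-3-hydroxychroman-4-one, via β-keto acid 11 (not isolated), via enediol 12 (not isolated)
Conditions: TFA/CH2Cl2 (1:4), 0 °C → rt; evaporate; toluene, TFA (5 mol %), 60 °C, Ar
Reagents that add atoms: none
Why: Acidolysis of the tert-butyl ester, decarboxylation of the α-hydroxy β-keto acid to the enediol and acid-catalysed ketonisation toward the aryl ketone (C3 protonation leaves a cation at C4 stabilised by ring A) should, being reversible at C3 only, settle on the 2,3-trans isomer with 2-aryl and 3-hydroxyl equatorial and the hydroxyl hydrogen-bonded to C4=O, while C2 is untouched because no enolate is formed and O4' is still benzylated.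

Step 7
Reactants: 13 (2R,3R)-5,7-bis(benzyloxy)-6,8-bis[4-(benzyloxy)benzyl]-2-[4-(benzyloxy)phenyl]-3-hydroxychroman-4-one
Product: 14 gericudranin D, (2R,3R)-3,5,7-trihydroxy-6,8-bis(4-hydroxybenzyl)-2-(4-hydroxyphenyl)chroman-4-one
Conditions: H2 (1 atm), Pd/C (10 wt %), EtOAc/MeOH, rt
Reagents that add atoms: none
Why: Hydrogenolysis of the five benzyl aryl ethers under neutral conditions should leave the trans acyloin, the C2–O1 bond and the diarylmethane CH2 groups intact, and no base is present that could epimerise C2 of the free phenol.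

**Compound list**

1 | 2,4,6-trihydroxybenzaldehyde | O=Cc1c(O)cc(O)cc1O | starting material
2 | 4-(benzyloxy)benzyl alcohol | OCc1ccc(OCc2ccccc2)cc1 | starting material
3 | 3,5-bis[4-(benzyloxy)benzyl]-2,4,6-trihydroxybenzaldehyde | O=Cc1c(O)c(Cc2ccc(OCc3ccccc3)cc2)c(O)c(Cc2ccc(OCc3ccccc3)cc2)c1O | intermediate
4 | 4,6-bis(benzyloxy)-3,5-bis[4-(benzyloxy)benzyl]-2-hydroxybenzaldehyde | O=Cc1c(O)c(Cc2ccc(OCc3ccccc3)cc2)c(OCc2ccccc2)c(Cc2ccc(OCc3ccccc3)cc2)c1OCc1ccccc1 | intermediate
5 | 4-(benzyloxy)benzaldehyde | O=Cc1ccc(OCc2ccccc2)cc1 | starting material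
6 | tert-butyl dichloroacetate | CC(C)(C)OC(=O)C(Cl)Cl | starting material
7 | tert-butyl 3-[4-(benzyloxy)phenyl]-2-chlorooxirane-2-carboxylate (racemic, diastereomer mixture; not isolated) | CC(C)(C)OC(=O)C1(Cl)OC1c1ccc(OCc2ccccc2)cc1 | intermediate
8 | tert-butyl 3-[4-(benzyloxy)phenyl]-3-chloro-2-oxopropanoate (racemic) | CC(C)(C)OC(=O)C(=O)C(Cl)c1ccc(OCc2ccccc2)cc1 | intermediate
9 | tert-butyl 3-{3,5-bis(benzyloxy)-2,4-bis[4-(benzyloxy)benzyl]-6-formylphenoxy}-3-[4-(benzyloxy)phenyl]-2-oxopropanoate (racemic, equilibrating through its enol) | CC(C)(C)OC(=O)C(=O)C(Oc1c(C=O)c(OCc2ccccc2)c(Cc2ccc(OCc3ccccc3)cc2)c(OCc2ccccc2)c1Cc1ccc(OCc2ccccc2)cc1)c1ccc(OCc2ccccc2)cc1 | intermediate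
10 | tert-butyl (2R,3R)-5,7-bis(benzyloxy)-6,8-bis[4-(benzyloxy)benzyl]-2-[4-(benzyloxy)phenyl]-3-hydroxy-4-oxochromane-3-carboxylate (3-OH trans to 2-aryl) | O=C1c2c(OCc3ccccc3)c(Cc3ccc(OCc4ccccc4)cc3)c(OCc3ccccc3)c(Cc3ccc(OCc4ccccc4)cc3)c2O[C@H](c2ccc(OCc3ccccc3)cc2)[C@]1(O)C(=O)OC(C)(C)C | intermediate
11 | (2R,3R)-5,7-bis(benzyloxy)-6,8-bis[4-(benzyloxy)benzyl]-2-[4-(benzyloxy)phenyl]-3-hydroxy-4-oxochromane-3-carboxylic acid (not isolated) | O=C1c2c(OCc3ccccc3)c(Cc3ccc(OCc4ccccc4)cc3)c(OCc3ccccc3)c(Cc3ccc(OCc4ccccc4)cc3)c2O[C@H](c2ccc(OCc3ccccc3)cc2)[C@]1(O)C(=O)O | intermediate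
12 | (2R)-5,7-bis(benzyloxy)-6,8-bis[4-(benzyloxy)benzyl]-2-[4-(benzyloxy)phenyl]-2H-chromene-3,4-diol (not isolated) | OC1=C(O)c2c(OCc3ccccc3)c(Cc3ccc(OCc4ccccc4)cc3)c(OCc3ccccc3)c(Cc3ccc(OCc4ccccc4)cc3)c2O[C@@H]1c1ccc(OCc2ccccc2)cc1 | intermediate
13 | (2R,3R)-5,7-bis(benzyloxy)-6,8-bis[4-(benzyloxy)benzyl]-2-[4-(benzyloxy)phenyl]-3-hydroxychroman-4-one | O=C1c2c(OCc3ccccc3)c(Cc3ccc(OCc4ccccc4)cc3)c(OCc3ccccc3)c(Cc3ccc(OCc4ccccc4)cc3)c2O[C@H](c2ccc(OCc3ccccc3)cc2)[C@H]1O | intermediate
14 | gericudranin D, (2R,3R)-3,5,7-trihydroxy-6,8-bis(4-hydroxybenzyl)-2-(4-hydroxyphenyl)chroman-4-one | O=C1c2c(O)c(Cc3ccc(O)cc3)c(O)c(Cc3ccc(O)cc3)c2O[C@H](c2ccc(O)cc2)[C@H]1O | target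

**Count**

Total steps: 7. Longest linear sequence: 6 steps (steps 1, 2, 4, 5, 6, 7); step 3 is a one-step side branch.

**Steps most likely to fail**

1. Step 5 (proposed new method). The carbene may fail to engage the hindered, electron-rich aldehyde; the substrate may rest as its enol and stall the addition; aldol closure of the C2 enol may compete; or discrimination between the two enantiomers of the keto form may be poor. Fallback in known chemistry, closing ring C through the O1–C2 bond instead: it sets out from 4 and comes back to the route at 13. Phenol 4 is protected (NaH, MOMCl, DMF) as 4,6-bis(benzyloxy)-3,5-bis[4-(benzyloxy)benzyl]-2-(methoxymethoxy)benzaldehyde F1. Addition of MeMgBr (THF, 0 °C) gives the secondary carbinol F2, and Dess–Martin oxidation gives the acetophenone F3. Claisen–Schmidt condensation with 5 (KOH, EtOH/THF) gives the (E)-chalcone F4. Juliá–Colonna epoxidation (poly-L-leucine, urea–H2O2, DBU, THF) should give the (2R,3S)-epoxy ketone F5. HCl in MeOH/THF at 50 °C then removes the methoxymethyl group, and the freed phenol opens the epoxide at the benzylic carbon with inversion (6-endo), which should give 13 directly.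

2. Step 6. Ketonisation of the enediol from the face anti to the 2-aryl group may deliver the 2,3-cis isomer kinetically; equilibration at C3 may be slow; and prolonged acid may open ring C from the enediol and erode C2. Fallback, replacing thermodynamic equilibration by a stereospecific substitution: it sets out from 10 and comes back at 13. Acidolysis and decarboxylation are run without equilibration (TFA/CH2Cl2, 0 °C; then toluene, rt), and the kinetic product is accepted, namely (2R,3S)-5,7-bis(benzyloxy)-6,8-bis[4-(benzyloxy)benzyl]-2-[4-(benzyloxy)phenyl]-3-hydroxychroman-4-one F6. Mitsunobu reaction with 4-nitrobenzoic acid (PPh3, DIAD, THF, 0 °C) inverts C3 to the (2R,3R) 4-nitrobenzoate F7. Mild methanolysis (Et3N, MeOH, rt) then gives 13.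

3. Step 4. O-alkylation of the hindered, hydrogen-bonded phenoxide may be outrun by base-induced decomposition of the chloro keto ester or by aldol closure of the product onto the formyl group. Fallback, making the ether by epoxide opening and setting the ketone afterwards: it sets out from 4 and 5 and comes back at 9. Darzens condensation of 5 with tert-butyl chloroacetate (t-BuOK, THF) gives tert-butyl 3-[4-(benzyloxy)phenyl]oxirane-2-carboxylate F8. The phenoxide of 4 (Cs2CO3, DMF, 60 °C) opens it at the benzylic carbon to the β-aryloxy α-hydroxy ester F9. Dess–Martin oxidation (CH2Cl2, NaHCO3, rt), which leaves the aryl aldehyde alone, gives 9.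

**Further compounds**

F1 | step 5 | 4,6-bis(benzyloxy)-3,5-bis[4-(benzyloxy)benzyl]-2-(methoxymethoxy)benzaldehyde | COCOc1c(C=O)c(OCc2ccccc2)c(Cc2ccc(OCc3ccccc3)cc2)c(OCc2ccccc2)c1Cc1ccc(OCc2ccccc2)cc1
F2 | step 5 | 1-{4,6-bis(benzyloxy)-3,5-bis[4-(benzyloxy)benzyl]-2-(methoxymethoxy)phenyl}ethan-1-ol (racemic) | COCOc1c(C(C)O)c(OCc2ccccc2)c(Cc2ccc(OCc3ccccc3)cc2)c(OCc2ccccc2)c1Cc1ccc(OCc2ccccc2)cc1
F3 | step 5 | 1-{4,6-bis(benzyloxy)-3,5-bis[4-(benzyloxy)benzyl]-2-(methoxymethoxy)phenyl}ethan-1-one | COCOc1c(C(C)=O)c(OCc2ccccc2)c(Cc2ccc(OCc3ccccc3)cc2)c(OCc2ccccc2)c1Cc1ccc(OCc2ccccc2)cc1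
F4 | step 5 | (E)-1-{4,6-bis(benzyloxy)-3,5-bis[4-(benzyloxy)benzyl]-2-(methoxymethoxy)phenyl}-3-[4-(benzyloxy)phenyl]prop-2-en-1-one | COCOc1c(C(=O)/C=C/c2ccc(OCc3ccccc3)cc2)c(OCc2ccccc2)c(Cc2ccc(OCc3ccccc3)cc2)c(OCc2ccccc2)c1Cc1ccc(OCc2ccccc2)cc1
F5 | step 5 | {4,6-bis(benzyloxy)-3,5-bis[4-(benzyloxy)benzyl]-2-(methoxymethoxy)phenyl}{(2R,3S)-3-[4-(benzyloxy)phenyl]oxiran-2-yl}methanone | COCOc1c(C(=O)[C@@H]2O[C@H]2c2ccc(OCc3ccccc3)cc2)c(OCc2ccccc2)c(Cc2ccc(OCc3ccccc3)cc2)c(OCc2ccccc2)c1Cc1ccc(OCc2ccccc2)cc1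
F6 | step 6 | (2R,3S)-5,7-bis(benzyloxy)-6,8-bis[4-(benzyloxy)benzyl]-2-[4-(benzyloxy)phenyl]-3-hydroxychroman-4-one | O=C1c2c(OCc3ccccc3)c(Cc3ccc(OCc4ccccc4)cc3)c(OCc3ccccc3)c(Cc3ccc(OCc4ccccc4)cc3)c2O[C@H](c2ccc(OCc3ccccc3)cc2)[C@@H]1O
F7 | step 6 | (2R,3R)-5,7-bis(benzyloxy)-6,8-bis[4-(benzyloxy)benzyl]-2-[4-(benzyloxy)phenyl]-4-oxochroman-3-yl 4-nitrobenzoate | O=C1c2c(OCc3ccccc3)c(Cc3ccc(OCc4ccccc4)cc3)c(OCc3ccccc3)c(Cc3ccc(OCc4ccccc4)cc3)c2O[C@H](c2ccc(OCc3ccccc3)cc2)[C@H]1OC(=O)c1ccc([N+](=O)[O-])cc1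
F8 | step 4 | tert-butyl 3-[4-(benzyloxy)phenyl]oxirane-2-carboxylate (racemic) | CC(C)(C)OC(=O)C1OC1c1ccc(OCc2ccccc2)cc1
F9 | step 4 | tert-butyl 3-{3,5-bis(benzyloxy)-2,4-bis[4-(benzyloxy)benzyl]-6-formylphenoxy}-3-[4-(benzyloxy)phenyl]-2-hydroxypropanoate (racemic) | CC(C)(C)OC(=O)C(O)C(Oc1c(C=O)c(OCc2ccccc2)c(Cc2ccc(OCc3ccccc3)cc2)c(OCc2ccccc2)c1Cc1ccc(OCc2ccccc2)cc1)c1ccc(OCc2ccccc2)cc1
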